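The data are simulated with made-up constants; noise was put on by code.

If I charged more free catalyst to the flask, how much faster would left-handed product form at the stated conversion?

| flask | left-handed substrate | right-handed substrate | partner | protic impurity | free catalyst | remark |
|---|---|---|---|---|---|---|
| elm | 39 mM | 39 mM | 1.4 equiv | 19.5 mM | 0.5 mol% | run made earlier |
| maple | 39 mM | 39 mM | 2.2 equiv | 19.5 mM | 0.5 mol% | run made earlier |
| alder | 39 mM | 39 mM | 1 equiv | 19.5 mM | 0.25 mol% | run made earlier |
| flask | 39 mM | 39 mM | 1.00 equiv | 19.5 mM | 0.5 mol% |  |
- elm (time / d: left-handed product / %, left-handed substrate / %): 0.625: 21.8, 27.6; 1.67: 35.1, 14.7; 3.00: 40.6, 9.3; 5.00: 44.8, 6.1; 8.00: 45.8, 4.1; 10.0: 45.9, 3.5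
- maple (time / d: left-handed product / %, left-handed substrate / %): 0.833: 33.2, 15.6; 1.25: 39.5, 10.3; 2.00: 45.8, 3.9; 4.00: 50.3, 0.1; 6.00: 49.5, 0.3; 10.0: 50.0, 0.6
- alder (time / d: left-handed product / %, left-handed substrate / %): 2.08: 19.9, 29.2; 4.00: 26.7, 22.7; 6.00: 27.8, 22.0; 8.00: 28.5, 20.4; 10.0: 29.2, 20.5

(each reading ± 0.5 percentage points)
* apparent order in free catalyst when 30% of the left-handed substrate and right-handed substrate together are converted (percent change of the rate of making left-handed product for one percent more free catalyst charged)
- free catalyst is single-handed; left-handed substrate and right-handed substrate are mirror images of each other, charged as a racemate, each of them at the stated concentration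
- steps that have been proposed: free catalyst + left-handed substrate <-> catalyst intermediate A; free catalyst + right-handed substrate <-> catalyst intermediate B; partner + catalyst intermediate A -> free catalyst + left-handed product; partner + catalyst intermediate B -> free catalyst + right-handed product; partner + protic impurity -> quenched reagent

I treated substrate binding as an equilibrium, so the bound share of free catalyst followed the substrate left, and I used product made as my clock. Partner enters both product and quenched reagent at first order, so it cancels from their ratio. The protic impurity then falls along that clock with an exponent E, the log of charged over left, and E goes inversely with catalyst. Catalyst therefore acts once directly and once through u, the partner left, which I took as the limiting reagent. With h the impurity left, more catalyst spares partner by hE, so I took the order as one plus hE/u, and hE/u is the surplus order.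

As fractions of both substrates charged, the flask holds partner 0.500 and impurity 0.250. The alder run has the same charge with half the catalyst. First I took alder as finished at its last reading:

quenched 0.208, impurity left 0.0420, E 1.78
flask: E 0.892, impurity left 0.102, u 0.0525, surplus order 1.74

The weak link was "finished", since the alder readings of product were still rising, by 0.00350 d⁻¹. The elm run, at similar left-handed substrate, gave the rate per partner; for its quench I used the first-pass value of the flask, which has the same catalyst loading:

elm: 0.475 d⁻¹
alder: u 0.0147, quenched 0.193, E 1.48
flask: E 0.742, impurity left 0.119, u 0.0691, surplus order 1.28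

My order was 2.28, whereas the forecast said 3.5, with partner “close to exhaustion”. The flask gave 2.1.

    free catalyst + left-handed substrate ⇌ catalyst intermediate A (K = 34.0 L mol⁻¹, k = 0.440 L mol⁻¹ s⁻¹)
    free catalyst + right-handed substrate ⇌ catalyst intermediate B (K = 8.80 L mol⁻¹, k = 4.70 L mol⁻¹ s⁻¹)
    partner + catalyst intermediate A → free catalyst + left-handed product (k = 0.110 L mol⁻¹ s⁻¹)
    partner + catalyst intermediate B → free catalyst + right-handed product (k = 0.00410 L mol⁻¹ s⁻¹)
    partner + protic impurity → quenched reagent (k = 2.30 × 10⁻⁴ L mol⁻¹ s⁻¹)

The flask's surplus order was 1.10, against my 1.28. With the step from partner and protic impurity to quenched reagent removed from this flask, E is zero and the surplus order should vanish. That run's order fell from 2.1 to 1.0.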